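**Assumption:** the target has no stereocentre and no configurationally stable axis (the diaryl ether rotates freely), so "single enantiomer" simply means the achiral compound as drawn.

## Retrosynthetic overview

1. Target 11 ⇒ its methyl ether 9; the O–Me cleavage is done last.
2. 9 ⇒ phenolate of 3 + benzyne + a "Br⁺" donor; the diaryl ether C–O bond and the ortho C–Br of ring B are made in one three-component event.
3. 3 (4,5,6-tribromoguaiacol) ⇒ guaiacol + 3 Br2; free OH and OMe together dictate the Br pattern, so bromination must precede O-arylation.
4. No ring is constructed: ring A comes intact from guaiacol and ring B from the benzyne precursor.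

## Route

**Step 1**
Reactants: 1 guaiacol (2-methoxyphenol); 2 bromine
Product: 3 2,3,4-tribromo-6-methoxyphenol (4,5,6-tribromoguaiacol)
Conditions: Br2 (3.05 equiv), AcOH, 15 °C → rt, 16 h; aq. NaHSO3; recrystallise
Reagents that add atoms: bromine 2 (BrBr)
Why: Electrophilic aromatic bromination in which the free OH sends Br to its para and ortho positions (C4, C6) and the OMe sends the third Br para to itself (C5), leaving only the least activated C3–H (meta to OH), so three equivalents should stop at the 4,5,6-tribromo compound; no stereocentre is formed.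

**Step 2**
Reactants: 3 2,3,4-tribromo-6-methoxyphenol; 4 2-(trimethylsilyl)phenyl trifluoromethanesulfonate; 5 1,2-dibromo-1,1,2,2-tetrachloroethane
Product: 9 1,2,3-tribromo-4-(2-bromophenoxy)-5-methoxybenzene, via potassium phenolate 6 (not isolated), via benzyne 7 (not isolated), via aryl anion 8 (not isolated)
Conditions: KH (1.0 equiv), THF, 0 °C; then 5 (1.2 equiv), KF (3 equiv), 18-crown-6 (3 equiv), 4 (1.6 equiv, syringe pump), THF, 0 °C → rt
Reagents that add atoms: 2-(trimethylsilyl)phenyl trifluoromethanesulfonate 4 (C[Si](C)(C)c1ccccc1OS(=O)(=O)C(F)(F)F); 1,2-dibromo-1,1,2,2-tetrachloroethane 5 (BrC(Cl)(Cl)C(Cl)(Cl)Br)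
Why: Proposed new method: a three-component aryne 1,2-bromo-aryloxylation (formal insertion of benzyne into an ArO–Br bond) in which the proton-free crown-activated phenolate 6 adds to fluoride-generated benzyne 7 and the resulting 2-aryloxyphenyl anion 8, having no O–H or acidic C–H to quench it in THF, is intercepted by halophilic attack on 5 (irreversible loss of C2Cl4 and bromide), forming the C–O and ortho C–Br bonds together with no regiochemical issue because benzyne is symmetric; the closest known reaction types are the fluoride-triggered aryne O-arylation of phenols (which ends in protonation) and aryne σ-insertion/three-component amino-halogenation with electrophilic halogen donors; no stereocentre is formed.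

**Step 3**
Reactants: 9 1,2,3-tribromo-4-(2-bromophenoxy)-5-methoxybenzene
Product: 11 3,4,5-tribromo-2-(2-bromophenoxy)phenol, via aryloxydibromoborane 10 (not isolated)
Conditions: BBr3 (3 equiv), CH2Cl2, −78 °C → rt; then H2O
Reagents that add atoms: none
Why: Lewis-acid ether cleavage (BBr3 demethylation) in which boron binds the alkyl aryl ether oxygen and bromide attacks the methyl carbon by SN2, a path closed to the diaryl ether and harmless to aryl bromides, after which hydrolysis of the aryloxyborane frees the phenol; no stereocentre is involved.

## Compound list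

1 | guaiacol (2-methoxyphenol) | COc1ccccc1O | starting material
2 | bromine | BrBr | starting material
3 | 2,3,4-tribromo-6-methoxyphenol (4,5,6-tribromoguaiacol) | COc1cc(Br)c(Br)c(Br)c1O | intermediate
4 | 2-(trimethylsilyl)phenyl trifluoromethanesulfonate | C[Si](C)(C)c1ccccc1OS(=O)(=O)C(F)(F)F | starting material
5 | 1,2-dibromo-1,1,2,2-tetrachloroethane | BrC(Cl)(Cl)C(Cl)(Cl)Br | starting material
6 | potassium 2,3,4-tribromo-6-methoxyphenolate | [K+].[O-]c1c(OC)cc(Br)c(Br)c1Br | intermediate
7 | benzyne | C1=CC=CC#C1 | intermediate
8 | potassium 2-(2,3,4-tribromo-6-methoxyphenoxy)phenide | [K+].COc1cc(Br)c(Br)c(Br)c1Oc1cccc[c-]1 | intermediate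
9 | 1,2,3-tribromo-4-(2-bromophenoxy)-5-methoxybenzene | COc1cc(Br)c(Br)c(Br)c1Oc1ccccc1Br | intermediate
10 | dibromo[3,4,5-tribromo-2-(2-bromophenoxy)phenoxy]borane | BrB(Br)Oc1cc(Br)c(Br)c(Br)c1Oc1ccccc1Br | intermediate
11 | 3,4,5-tribromo-2-(2-bromophenoxy)phenol | Oc1cc(Br)c(Br)c(Br)c1Oc1ccccc1Br | target

## Step count and risks

Total steps: 3. Longest linear sequence: 3 (1 → 3 → 9 → 11).

**Most likely to fail, in order:**

**Step 2 (proposed new reaction).**
- Risks: anion 8 may be protonated before bromine transfer, giving the des-bromo ether. The hindered, weakly nucleophilic phenolate 6 may lose benzyne to fluoride or bromide. 6 may be ipso-brominated by 5; this should be tolerable, because the resulting bromocyclohexadienone is itself a Br⁺ donor toward 8 and returns 6.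
- Fallback (known chemistry), from 3 back to 9: 1-bromo-2-iodobenzene is oxidised with mCPBA/TsOH·H2O in MeCN and condensed in the same pot with 1,3,5-trimethoxybenzene to give (2-bromophenyl)(2,4,6-trimethoxyphenyl)iodonium 4-methylbenzenesulfonate F4. Phenol 3 is then O-arylated with F4 (K2CO3 or t-BuOK, toluene, 50–80 °C) by metal-free ligand coupling at iodine. The trimethoxyphenyl group is the non-transferred dummy and the ortho-substituted aryl transfers preferentially, giving 9.

**Step 1.**
- Risks: over-bromination to tetrabromoguaiacol, or contamination by the 3,4,5-isomer.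
- Fallback, from 1 back to 3, fixing the pattern position by position: 1 is acetylated (Ac2O, pyridine) to 2-methoxyphenyl acetate F1. With the phenol masked, NBS in MeCN brominates para to OMe, giving 5-bromo-2-methoxyphenyl acetate F2. Saponification (NaOH, MeOH/H2O, then HCl) gives 5-bromo-2-methoxyphenol F3. Its free OH now has exactly one open para and one open ortho position, so bromine 2 (2.05 equiv, AcOH, rt) gives 3 unambiguously.

**Step 3.**
- Risk: the electron-poor, hindered OMe oxygen may bind BBr3 poorly, so cleavage is sluggish or forcing conditions cause damage.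
- Fallback, from 9 back to 11, reversing the polarity of the cleavage: SN2 demethylation at carbon with LiI in 2,4,6-collidine at 150 °C. This is favoured by the same electron-poor ring, which makes the phenolate a good leaving group. It gives lithium 3,4,5-tribromo-2-(2-bromophenoxy)phenolate F5, and acidification (aq. HCl) gives 11.

## Further compounds

F1 | step 1 | 2-methoxyphenyl acetate | COc1ccccc1OC(C)=O
F2 | step 1 | 5-bromo-2-methoxyphenyl acetate | COc1ccc(Br)cc1OC(C)=O
F3 | step 1 | 5-bromo-2-methoxyphenol | COc1ccc(Br)cc1O
F4 | step 2 | (2-bromophenyl)(2,4,6-trimethoxyphenyl)iodonium 4-methylbenzenesulfonate | COc1cc(OC)c([I+]c2ccccc2Br)c(OC)c1.Cc1ccc(cc1)S(=O)(=O)[O-]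
F5 | step 3 | lithium 3,4,5-tribromo-2-(2-bromophenoxy)phenolate | [Li+].[O-]c1cc(Br)c(Br)c(Br)c1Oc1ccccc1Br
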